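**Retrosynthetic overview**
1. Ring C is the only ring made and it closes last: intramolecular Friedel–Crafts acylation (C4–C4a) of an (S)-2-aryl-2-hydroxy-3-aryloxypropanoic acid, then MOM removal.
2. The acid comes from a dioxolanyl carbinol by acetonide hydrolysis, glycol cleavage and Pinnick oxidation. Its tertiary centre (future C3) is set by chelation-controlled addition of the B-ring aryl Grignard to an α-aryloxy ketone that carries the stereocentre of methyl (R)-glycerate acetonide (D-mannitol series).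
3. The ketone is assembled from 3,5-bis(MOM)-phloroglucinol and the chloromethyl ketone of the glycerate ester.
4. The B-ring bromide gets its prenyl group (C3'–C1'' bond) by aromatic Claisen [3,3] rearrangement of a 1,1-dimethylallyl aryl ether. The ether comes from Pd-catalysed O-allylation of a bromophenol made from 6-bromovanillin (MOM protection, Baeyer–Villiger).

Assumption: 6-bromovanillin (1) and tert-butyl 2-methylbut-3-en-2-yl carbonate (5) are taken as catalogue compounds; the target is the (3S) enantiomer encoded by the SMILES.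

**Route**

Step 1
Reactants: 1 2-bromo-4-hydroxy-5-methoxybenzaldehyde (6-bromovanillin)
Product: 2 2-bromo-5-methoxy-4-(methoxymethoxy)benzaldehyde
Conditions: MOMCl, iPr2NEt, CH2Cl2, 0 °C → rt
Reagents that add atoms: chloromethyl methyl ether (MOMCl), COCCl
Why: Williamson-type O-alkylation of the acidic phenol masks the future 5'-OH as an acetal that survives peracid, Pd(0), heat, base and organometallics.

Step 2
Reactants: 2 2-bromo-5-methoxy-4-(methoxymethoxy)benzaldehyde
Product: 4 2-bromo-5-methoxy-4-(methoxymethoxy)phenol, via aryl formate 3 (not isolated)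
Conditions: mCPBA, CH2Cl2, rt; then K2CO3 (cat.), MeOH, rt
Reagents that add atoms: 3-chloroperoxybenzoic acid (mCPBA), OOC(=O)c1cccc(Cl)c1
Why: Baeyer–Villiger (Dakin-type) oxidation; the electron-rich p-alkoxyaryl group migrates to give the aryl formate, which is transesterified to the phenol.

Step 3
Reactants: 4 2-bromo-5-methoxy-4-(methoxymethoxy)phenol; 5 tert-butyl 2-methylbut-3-en-2-yl carbonate
Product: 6 1-bromo-4-methoxy-5-(methoxymethoxy)-2-[(2-methylbut-3-en-2-yl)oxy]benzene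
Conditions: Pd(PPh3)4 (2 mol%), THF, 0 °C
Reagents that add atoms: none
Why: Tsuji–Trost decarboxylative O-allylation; the phenoxide attacks the π-(1,1-dimethylallyl)palladium complex at the tertiary terminus under kinetic control, and the electron-rich C–Br bond does not add to Pd(0) at 0 °C.

Step 4
Reactants: 6 1-bromo-4-methoxy-5-(methoxymethoxy)-2-[(2-methylbut-3-en-2-yl)oxy]benzene
Product: 8 1-bromo-2,4-dimethoxy-5-(methoxymethoxy)-3-(3-methylbut-2-en-1-yl)benzene, via ortho-prenyl phenol 7 (not isolated)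
Conditions: DMF, 125 °C; then K2CO3, MeI, rt
Reagents that add atoms: iodomethane, CI
Why: Aromatic Claisen [3,3]-sigmatropic rearrangement; with one ortho position blocked by Br and the para position by OMOM, the ether can only deliver (with allyl inversion) a normal prenyl group to the carbon between the two oxygens, and the phenol is methylated in the same pot (Williamson) before it can cyclise to a chroman.

Step 5
Reactants: 9 phloroglucinol (benzene-1,3,5-triol)
Product: 10 3,5-bis(methoxymethoxy)phenol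
Conditions: MOMCl (2.0 equiv), iPr2NEt, DMF, 0 °C → rt; chromatography
Reagents that add atoms: chloromethyl methyl ether (MOMCl), COCCl
Why: Statistical Williamson-type protection of the symmetric triphenol; the bis-ether is separated from mono- and tris-ethers.

Step 6
Reactants: 11 methyl (R)-2,2-dimethyl-1,3-dioxolane-4-carboxylate
Product: 12 (R)-2-chloro-1-(2,2-dimethyl-1,3-dioxolan-4-yl)ethan-1-one
Conditions: ICH2Cl, MeLi·LiBr, THF, −78 °C; aq NH4Cl
Reagents that add atoms: chloroiodomethane, ClCI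
Why: Nucleophilic acyl substitution by chloromethyllithium generated in situ by I/Li exchange (Barbier conditions); at −78 °C the reaction stops at the ketone stage and the α-alkoxy stereocentre is not enolised.

Step 7
Reactants: 10 3,5-bis(methoxymethoxy)phenol; 12 (R)-2-chloro-1-(2,2-dimethyl-1,3-dioxolan-4-yl)ethan-1-one
Product: 13 (R)-2-[3,5-bis(methoxymethoxy)phenoxy]-1-(2,2-dimethyl-1,3-dioxolan-4-yl)ethan-1-one
Conditions: K2CO3, NaI (cat.), acetone, rt
Reagents that add atoms: none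
Why: Williamson SN2 displacement on the activated α-chloroketone (Finkelstein catalysis) under mild heterogeneous base, which leaves the α-alkoxy stereocentre intact.

Step 8
Reactants: 8 1-bromo-2,4-dimethoxy-5-(methoxymethoxy)-3-(3-methylbut-2-en-1-yl)benzene; 13 (R)-2-[3,5-bis(methoxymethoxy)phenoxy]-1-(2,2-dimethyl-1,3-dioxolan-4-yl)ethan-1-one
Product: 16 (1S)-2-[3,5-bis(methoxymethoxy)phenoxy]-1-[2,4-dimethoxy-5-(methoxymethoxy)-3-(3-methylbut-2-en-1-yl)phenyl]-1-[(4R)-2,2-dimethyl-1,3-dioxolan-4-yl]ethan-1-ol, via aryllithium 14 (not isolated), via arylmagnesium bromide 15 (not isolated)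
Conditions: 8, n-BuLi, THF, −78 °C; MgBr2·OEt2, −78 → 0 °C; then 13, THF/Et2O, −78 → −20 °C; aq NH4Cl
Reagents that add atoms: none
Why: Br/Li exchange and transmetalation give the aryl Grignard, which adds under Cram-chelate control (Mg bridging C=O and the dioxolane O3, attack anti to the dioxolane C5), so the bought (R) centre sets the new tertiary carbinol as (1S).

Step 9
Reactants: 16 (1S)-2-[3,5-bis(methoxymethoxy)phenoxy]-1-[2,4-dimethoxy-5-(methoxymethoxy)-3-(3-methylbut-2-en-1-yl)phenyl]-1-[(4R)-2,2-dimethyl-1,3-dioxolan-4-yl]ethan-1-ol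
Product: 18 (2S)-3-[3,5-bis(methoxymethoxy)phenoxy]-2-[2,4-dimethoxy-5-(methoxymethoxy)-3-(3-methylbut-2-en-1-yl)phenyl]-2-hydroxypropanal, via triol 17 (not isolated)
Conditions: AcOH/H2O 4:1, 35 °C; evaporate; then NaIO4 (1.05 equiv), NaHCO3, THF/H2O, 0 °C
Reagents that add atoms: none
Why: Acetal hydrolysis then Malaprade glycol cleavage; one equivalent of periodate cleaves the unhindered primary/secondary diol much faster than the hindered tertiary carbinol, excising the controlling centre as the aldehyde carbon while the quaternary carbinol cannot epimerise.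

Step 10
Reactants: 18 (2S)-3-[3,5-bis(methoxymethoxy)phenoxy]-2-[2,4-dimethoxy-5-(methoxymethoxy)-3-(3-methylbut-2-en-1-yl)phenyl]-2-hydroxypropanal
Product: 19 (2S)-3-[3,5-bis(methoxymethoxy)phenoxy]-2-[2,4-dimethoxy-5-(methoxymethoxy)-3-(3-methylbut-2-en-1-yl)phenyl]-2-hydroxypropanoic acid
Conditions: NaClO2, NaH2PO4, 2-methylbut-2-ene, t-BuOH/H2O, 0 °C
Reagents that add atoms: sodium chlorite, [Na+].[O-]Cl=O
Why: Pinnick (Lindgren) oxidation of the crude aldehyde under buffered, scavenged conditions that spare the prenyl alkene, the MOM acetals and the electron-rich rings.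

Step 11
Reactants: 19 (2S)-3-[3,5-bis(methoxymethoxy)phenoxy]-2-[2,4-dimethoxy-5-(methoxymethoxy)-3-(3-methylbut-2-en-1-yl)phenyl]-2-hydroxypropanoic acid
Product: 22 sophonorol D [(3S)-3,5,7-trihydroxy-3-[5-hydroxy-2,4-dimethoxy-3-(3-methylbut-2-en-1-yl)phenyl]-2,3-dihydro-4H-chromen-4-one], via mixed anhydride 20 (not isolated), via O-trifluoroacetyl chromanone 21 (not isolated)
Conditions: TFAA (2.5 equiv), CH2Cl2, 0 °C → rt; evaporate; then 1 M HCl in MeOH, 35 °C
Reagents that add atoms: none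
Why: Intramolecular Friedel–Crafts acylation by the mixed trifluoroacetic anhydride, ortho to the ether oxygen of the symmetric phloroglucinol-type ring, closes the pyranone (the new ketone deactivates the ring); acid methanolysis then removes the trifluoroacetate and the three MOM acetals without touching the non-enolisable C3 centre.

**Compound list**
1 | 2-bromo-4-hydroxy-5-methoxybenzaldehyde (6-bromovanillin) | COc1cc(C=O)c(Br)cc1O | starting material
2 | 2-bromo-5-methoxy-4-(methoxymethoxy)benzaldehyde | COCOc1cc(Br)c(C=O)cc1OC | intermediate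
3 | 2-bromo-5-methoxy-4-(methoxymethoxy)phenyl formate | COCOc1cc(Br)c(OC=O)cc1OC | intermediate
4 | 2-bromo-5-methoxy-4-(methoxymethoxy)phenol | COCOc1cc(Br)c(O)cc1OC | intermediate
5 | tert-butyl 2-methylbut-3-en-2-yl carbonate | C=CC(C)(C)OC(=O)OC(C)(C)C | starting material
6 | 1-bromo-4-methoxy-5-(methoxymethoxy)-2-[(2-methylbut-3-en-2-yl)oxy]benzene | COCOc1cc(Br)c(OC(C)(C)C=C)cc1OC | intermediate
7 | 6-bromo-3-methoxy-4-(methoxymethoxy)-2-(3-methylbut-2-en-1-yl)phenol | COCOc1cc(Br)c(O)c(CC=C(C)C)c1OC | intermediate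
8 | 1-bromo-2,4-dimethoxy-5-(methoxymethoxy)-3-(3-methylbut-2-en-1-yl)benzene | COCOc1cc(Br)c(OC)c(CC=C(C)C)c1OC | intermediate
9 | phloroglucinol (benzene-1,3,5-triol) | Oc1cc(O)cc(O)c1 | starting material
10 | 3,5-bis(methoxymethoxy)phenol | COCOc1cc(O)cc(OCOC)c1 | intermediate
11 | methyl (R)-2,2-dimethyl-1,3-dioxolane-4-carboxylate | COC(=O)[C@H]1COC(C)(C)O1 | starting material
12 | (R)-2-chloro-1-(2,2-dimethyl-1,3-dioxolan-4-yl)ethan-1-one | ClCC(=O)[C@H]1COC(C)(C)O1 | intermediate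
13 | (R)-2-[3,5-bis(methoxymethoxy)phenoxy]-1-(2,2-dimethyl-1,3-dioxolan-4-yl)ethan-1-one | COCOc1cc(OCOC)cc(OCC(=O)[C@H]2COC(C)(C)O2)c1 | intermediate
14 | [2,4-dimethoxy-5-(methoxymethoxy)-3-(3-methylbut-2-en-1-yl)phenyl]lithium | [Li]c1cc(OCOC)c(OC)c(CC=C(C)C)c1OC | intermediate
15 | bromo[2,4-dimethoxy-5-(methoxymethoxy)-3-(3-methylbut-2-en-1-yl)phenyl]magnesium | Br[Mg]c1cc(OCOC)c(OC)c(CC=C(C)C)c1OC | intermediate
16 | (1S)-2-[3,5-bis(methoxymethoxy)phenoxy]-1-[2,4-dimethoxy-5-(methoxymethoxy)-3-(3-methylbut-2-en-1-yl)phenyl]-1-[(4R)-2,2-dimethyl-1,3-dioxolan-4-yl]ethan-1-ol | COc1c(OCOC)cc([C@](O)(COc2cc(OCOC)cc(OCOC)c2)[C@H]2COC(C)(C)O2)c(OC)c1CC=C(C)C | intermediate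
17 | (2R,3S)-4-[3,5-bis(methoxymethoxy)phenoxy]-3-[2,4-dimethoxy-5-(methoxymethoxy)-3-(3-methylbut-2-en-1-yl)phenyl]butane-1,2,3-triol | COc1c(OCOC)cc([C@](O)(COc2cc(OCOC)cc(OCOC)c2)[C@H](O)CO)c(OC)c1CC=C(C)C | intermediate
18 | (2S)-3-[3,5-bis(methoxymethoxy)phenoxy]-2-[2,4-dimethoxy-5-(methoxymethoxy)-3-(3-methylbut-2-en-1-yl)phenyl]-2-hydroxypropanal | COc1c(OCOC)cc([C@](O)(COc2cc(OCOC)cc(OCOC)c2)C=O)c(OC)c1CC=C(C)C | intermediate
19 | (2S)-3-[3,5-bis(methoxymethoxy)phenoxy]-2-[2,4-dimethoxy-5-(methoxymethoxy)-3-(3-methylbut-2-en-1-yl)phenyl]-2-hydroxypropanoic acid | COc1c(OCOC)cc([C@](O)(COc2cc(OCOC)cc(OCOC)c2)C(=O)O)c(OC)c1CC=C(C)C | intermediate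
20 | (2S)-3-[3,5-bis(methoxymethoxy)phenoxy]-2-[2,4-dimethoxy-5-(methoxymethoxy)-3-(3-methylbut-2-en-1-yl)phenyl]-2-(trifluoroacetoxy)propanoic trifluoroacetic anhydride | COc1c(OCOC)cc([C@](OC(=O)C(F)(F)F)(COc2cc(OCOC)cc(OCOC)c2)C(=O)OC(=O)C(F)(F)F)c(OC)c1CC=C(C)C | intermediate
21 | (3S)-3-[2,4-dimethoxy-5-(methoxymethoxy)-3-(3-methylbut-2-en-1-yl)phenyl]-5,7-bis(methoxymethoxy)-4-oxo-3,4-dihydro-2H-chromen-3-yl trifluoroacetate | COc1c(OCOC)cc([C@]2(OC(=O)C(F)(F)F)COc3cc(OCOC)cc(OCOC)c3C2=O)c(OC)c1CC=C(C)C | intermediate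
22 | sophonorol D, (3S)-3,5,7-trihydroxy-3-[5-hydroxy-2,4-dimethoxy-3-(3-methylbut-2-en-1-yl)phenyl]-2,3-dihydro-4H-chromen-4-one | COc1c(O)cc([C@]2(O)COc3cc(O)cc(O)c3C2=O)c(OC)c1CC=C(C)C | target

**Totals**
Total step count: 11. Longest linear sequence: 8 steps (1, 2, 3, 4, 8, 9, 10, 11).

**Three steps most likely to fail**

Step 8. The aryl Grignard may enolise the α-aryloxy ketone, or the aryloxy oxygen may compete as a chelating site and erode the diastereoselectivity. The fallback sets out from 12 (with 15 made from 8 as in step 8) and comes back at 16. The Grignard 15 is added at −78 °C to the chloromethyl ketone 12, where only the dioxolane oxygen can chelate and the more electrophilic carbonyl outruns enolisation. This gives, with the same facial sense, the chlorohydrin F1. K2CO3 in MeOH closes it to the epoxide F2. The phenoxide of 10 (Cs2CO3, DMF, 60 °C) then opens F2 at its CH2 terminus to give 16.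

Step 9. The free tertiary α-hydroxy aldehyde can be over-cleaved by periodate to a ketone, can undergo α-ketol rearrangement, or can cyclise prematurely onto the phloroglucinol ring. The fallback sets out from 16 and comes back at 19. TESOTf/2,6-lutidine converts 16 to the triethylsilyl ether F3. H5IO6 in EtOAc at 0 °C hydrolyses the acetonide to the diol F4 and cleaves it to the α-silyloxy aldehyde F5, which can neither be over-cleaved nor rearrange. Pinnick oxidation gives the α-silyloxy acid F6, and TBAF/AcOH removes the silyl group to give 19.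

Step 11. The hindered α-oxygenated acyl donor may decarbonylate or ionise at the tertiary benzylic position, or the ring may be trifluoroacetylated intermolecularly; the acid deprotection also risks dehydration to the isoflavone. The fallback sets out from 18 and comes back at 22. A chelating Lewis acid (MgBr2·OEt2, CH2Cl2, −40 °C) effects intramolecular Friedel–Crafts hydroxyalkylation of 18 to the chromane-3,4-diol F7 (C4 epimers). This is oxidised without purification by Dess–Martin periodinane/NaHCO3 to the tris-MOM 3-hydroxychromanone F8. 1 M HCl in MeOH then removes the MOM groups to give 22.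

**Further compounds**
F1 | step 8 | (1R)-2-chloro-1-[2,4-dimethoxy-5-(methoxymethoxy)-3-(3-methylbut-2-en-1-yl)phenyl]-1-[(4R)-2,2-dimethyl-1,3-dioxolan-4-yl]ethan-1-ol | COc1c(OCOC)cc([C@](O)(CCl)[C@H]2COC(C)(C)O2)c(OC)c1CC=C(C)C
F2 | step 8 | (4R)-4-{(2S)-2-[2,4-dimethoxy-5-(methoxymethoxy)-3-(3-methylbut-2-en-1-yl)phenyl]oxiran-2-yl}-2,2-dimethyl-1,3-dioxolane | COc1c(OCOC)cc([C@]3(CO3)[C@H]2COC(C)(C)O2)c(OC)c1CC=C(C)C
F3 | step 9 | {(1S)-2-[3,5-bis(methoxymethoxy)phenoxy]-1-[2,4-dimethoxy-5-(methoxymethoxy)-3-(3-methylbut-2-en-1-yl)phenyl]-1-[(4R)-2,2-dimethyl-1,3-dioxolan-4-yl]ethoxy}triethylsilane | COc1c(OCOC)cc([C@](O[Si](CC)(CC)CC)(COc2cc(OCOC)cc(OCOC)c2)[C@H]2COC(C)(C)O2)c(OC)c1CC=C(C)C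
F4 | step 9 | (2R,3S)-4-[3,5-bis(methoxymethoxy)phenoxy]-3-[2,4-dimethoxy-5-(methoxymethoxy)-3-(3-methylbut-2-en-1-yl)phenyl]-3-[(triethylsilyl)oxy]butane-1,2-diol | COc1c(OCOC)cc([C@](O[Si](CC)(CC)CC)(COc2cc(OCOC)cc(OCOC)c2)[C@H](O)CO)c(OC)c1CC=C(C)C
F5 | step 9 | (2S)-3-[3,5-bis(methoxymethoxy)phenoxy]-2-[2,4-dimethoxy-5-(methoxymethoxy)-3-(3-methylbut-2-en-1-yl)phenyl]-2-[(triethylsilyl)oxy]propanal | COc1c(OCOC)cc([C@](O[Si](CC)(CC)CC)(COc2cc(OCOC)cc(OCOC)c2)C=O)c(OC)c1CC=C(C)C
F6 | step 9 | (2S)-3-[3,5-bis(methoxymethoxy)phenoxy]-2-[2,4-dimethoxy-5-(methoxymethoxy)-3-(3-methylbut-2-en-1-yl)phenyl]-2-[(triethylsilyl)oxy]propanoic acid | COc1c(OCOC)cc([C@](O[Si](CC)(CC)CC)(COc2cc(OCOC)cc(OCOC)c2)C(=O)O)c(OC)c1CC=C(C)C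
F7 | step 11 | (3S,4RS)-3-[2,4-dimethoxy-5-(methoxymethoxy)-3-(3-methylbut-2-en-1-yl)phenyl]-5,7-bis(methoxymethoxy)-3,4-dihydro-2H-chromene-3,4-diol | COc1c(OCOC)cc([C@]2(O)COc3cc(OCOC)cc(OCOC)c3C2O)c(OC)c1CC=C(C)C
F8 | step 11 | (3S)-3-[2,4-dimethoxy-5-(methoxymethoxy)-3-(3-methylbut-2-en-1-yl)phenyl]-3-hydroxy-5,7-bis(methoxymethoxy)-2,3-dihydro-4H-chromen-4-one | COc1c(OCOC)cc([C@]2(O)COc3cc(OCOC)cc(OCOC)c3C2=O)c(OC)c1CC=C(C)C
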